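## The problem

Compound 23 is an unbranched C20 chain, numbered from the lactone carbonyl C1. Its C1–C5 end is closed through the C5 oxygen to a 4-hydroxy-5,6-dihydro-2H-pyran-2-one (the enol form of a β-keto-δ-lactone), and C12–C20 is a plain nonyl tail. Four secondary carbinol carbons sit in a 1,3,5,7-array: C5 (R), C7 (R), C9 (S) and C11 (S), with C5/C7 syn, C7/C9 anti and C9/C11 syn, separated only by methylene groups. There are no rings to join and no branches, so the task is to build the chain in order and to set each carbinol against its 1,3-neighbour. The syn pair C9/C11 can be fixed by a ring. C7 and C5 each lie two atoms from a centre that steers only weakly once silylated, so they need reagent or catalyst control, or a cyclic acetal. The fragile elements are the enolised keto-lactone (acidic, opened by nucleophilic base, with C3 within reach of the C7 hydroxyl), every β-oxygenated carbonyl intermediate (E1cB loss), α-oxygenated aldehydes (epimerisation) and 1,3-diol silyl ethers (migration). The pyranone is therefore made late and unmasked under mild conditions. The enabling feature is the stretch C7–C12: with oxygen on C7, C9 and C11 and C9/C11 syn, it is all-cis cyclohexane-1,3,5-triol cut between C7 and C12, so a ring-cleaving oxidation of the derived meso ketone opens the ring and distinguishes its two ends in one step.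

## Retrosynthesis

**Pyranone and protecting groups (23 ⇒ 22 ⇒ 21).** The three O–Si bonds are cut last and the C1–O(C5) acyl bond before them. This leads to tris-silyl lactone 22 and then to δ-hydroxy-β-keto ester 21. Closing the lactone from 21 is preferred to carrying the acidic enol-lactone through the synthesis. With C7, C9 and C11 silylated, the C5 hydroxyl is the only one free, so only the six-membered ring can form. The forward steps must lactonise without retro-aldol or elimination, and desilylate without opening the lactone.

**C4–C5 (21 ⇒ 18 + 19).** Cutting C4–C5 gives aldehyde 18 and the acetoacetate dienolate equivalent 19. The neighbouring cuts (C2–C3 by Claisen condensation, C5–C6 by a second allylation) would need extra steps to bring in C1–C3. The C4–C5 cut delivers four carbons, the keto ester and the C5 carbinol in one bond formation. The forward aldol must add to one face of 18 under catalyst control and place C5 syn to C7 against the weak bias of a β-silyloxy group.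

**C6–C7 (18 ⇒ 16 ⇒ 15 ⇒ 13).** Aldehyde 18 is the ozonolysis product of terminal alkene 16, the silyl ether of homoallylic alcohol 15. Cutting C6–C7 of 15 gives aldehyde 13 and an allyl unit. Allylboration is chosen over an acetate aldol because the chiral allylborane sets C7 by reagent control and the alkene is a stable masked aldehyde. The forward reaction must deliver C7 anti to C9 irrespective of the substrate.

**C12–C13 (13 ⇒ 12 ⇒ 11 ⇒ 8 + 9).** Aldehyde 13 comes from Weinreb amide 12, the hydrogenation product of alkene 11. Cutting C12=C13 gives aldehyde 8 and the C8 phosphonium salt 9. The C7 terminus is carried as an N-methoxy-N-methylamide so that the C12 aldehyde is the only electrophile the ylide sees. The olefination must not epimerise C11, which is α to the aldehyde.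

**Reconnection to the lactone (8 ⇒ 7 ⇒ 6).** In hydroxy amide 7 the acyl carbon C7 and the carbinol carbon C12 are five atoms apart. Joining them through oxygen gives seven-membered lactone 6. This is the operation that tells the two chain ends apart. Lactone 6 carries only C9 and C11.

**Key cut (6 ⇒ 4).** Removing the ring oxygen and reconnecting C7–C12 leads to meso ketone 4. A Baeyer–Villiger oxidation of 4 forms the C12–O bond and cleaves C7–C12. Ketone 4 is achiral, and its syn C9/C11 relationship is already built in. The forward step must choose between the two enantiotopic α-methylenes.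

**Origin of the ring (4 ⇒ 3 ⇒ 2 ⇒ 1).** Ketone 4 is the oxidation product of bis-silyl ether 3, made from all-cis triol 2, the hydrogenation product of phloroglucinol 1. Triol 2 is also an article of commerce, so the first step can be bought out.

## Roads not taken

**Alternative 1:** The chain is cut to the C2-symmetric bis(benzylidene acetal) A1, which spans C3–C13 with oxygen on C5, C7, C9 and C11 and a vinyl group at each end. The forward key step treats diene tetraol A2 with Re2O7 and benzaldehyde dimethyl acetal. Both primary allylic hydroxyls shift inward through perrhenate esters by [3,3] rearrangement. The transposed hydroxyls at C5 and C11 are trapped with those at C7 and C9 as all-equatorial 2-phenyl-1,3-dioxanes. The merits are real. Two stereocentres are set at once under thermodynamic control without a chiral reagent, the syn/anti/syn pattern of the target maps exactly onto A1, and the protecting groups arrive in the same step. In stereochemical economy this road is better than the chosen plan, which spends three reagent- or catalyst-controlled steps. The weak points are at the ends. A1 has two homotopic vinyl groups, one of which must become the nonyl tail and the other the C1–C4 keto-lactone. Stopping a reaction at one of two identical termini is statistical. The vinyl carbon C4 must also be turned into a methylene next to a new C3 ketone, which costs several steps. A2 itself needs the anti C7/C9 diol in enantiopure form. Against this, the chosen plan offers two chemically distinct ends (acyl and alkoxy) from the same step that fixes absolute configuration, and a commodity starting material.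

**Alternative 2:** The cuts are C7–C8 and C10–C11. The product of the key step is A3, and the fragments are aldehyde A4 (C3–C7), decanal A5 (C11–C20) and a three-carbon linchpin. The linchpin is a γ-borylated allyl(diisopinocampheyl)borane made in the flask from allenylboronate A6 and (Ipc)2BH. It adds first to A4. The α-substituted allylboronate so formed then adds to A5. This gives both carbinol centres in a 1,5-anti relationship and the E alkene C8=C9. This is the most convergent road: two C–C bonds and two stereocentres in one flask, and a tail that needs no olefination or hydrogenation. In step count to the C3–C20 skeleton it is shorter than the chosen plan. Its weakness for this target is that A3 has no oxygen on C9. Hydration of the C8=C9 alkene must be regioselective for C9 and anti to C7, which adds steps and a new stereochemical problem. The ester carbon of A3 is C3, so C1–C2 are still missing. C5 must be bought with A4, a β-silyloxy aldehyde prone to elimination. The chosen plan has the C9 and C11 oxygens in place and syn from the first step, which is what A3 lacks.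

**Alternative 3:** The cut is C3–C4 at the end of the synthesis. The product of the key step is β-lactone A7, formed from terminal epoxide A8 under CO with [(salph)Al(THF)2][Co(CO)4]. The aluminium cation activates the epoxide, the cobaltate opens it at the unhindered C4, and CO insertion and ring closure follow, leaving C5 untouched. The strained acyl group can then acylate an acetate enolate to give the C1–C5 keto ester. The step is catalytic and atom-economical, and it retains the C5 configuration. As an endgame it is at least as clean as an aldol that has to create C5 under catalyst control. It adds only one carbon, however, and addresses none of the four stereocentres. A8 needs all of them, including a configured epoxide. It also needs pressurised CO, and opening the β-lactone at the acyl carbon competes with attack at C5. The chosen plan sets against it a four-carbon nucleophile that forms C4–C5 and brings C1–C3 in one step. For the polyol the alternative offers nothing.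

Key step: step 4

## Route

Remark 1: the sense of induction of the N,N'-dioxide ligand in step 4 is not assigned in advance, while that of BINOL in step 13 is assigned by analogy with simple aliphatic aldehydes; both ligands are available in either mirror-image form, so the N,N'-dioxide enantiomer is chosen by stereochemical correlation of the step 4 product, and the BINOL antipode is used if the first correlation of the step 13 product shows the opposite sense.

Remark 2: diene 19 is treated as a purchased reagent; it is otherwise made from methyl acetoacetate by two successive silylations.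

Step 1
Reactants: 1 phloroglucinol
Product: 2 all-cis-cyclohexane-1,3,5-triol
Conditions: H2 (70 bar), 5% Rh/Al2O3, EtOH, 60 °C
Reagents that add atoms: none
Why: Heterogeneous arene hydrogenation on rhodium delivers hydrogen to one face of the adsorbed ring, so the three hydroxyls should emerge mutually cis; the meso all-cis triol is expected to crystallise away from deoxygenated by-products.

Step 2
Reactants: 2 all-cis-cyclohexane-1,3,5-triol
Product: 3 all-cis-3,5-bis(tert-butyldimethylsilyloxy)cyclohexan-1-ol
Conditions: TBSCl (2.1 equiv), imidazole, DMF, 0 °C → rt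
Reagents that add atoms: tert-butyldimethylsilyl chloride, CC(C)(C)[Si](C)(C)Cl
Why: Silyl ether formation; the three hydroxyls are equivalent, so mono- and bis-silylation each give a single constitutional isomer and only the degree of silylation is steered by stoichiometry, with mono- and tris-silylated material returned to the process.

Step 3
Reactants: 3 all-cis-3,5-bis(tert-butyldimethylsilyloxy)cyclohexan-1-ol
Product: 4 (3R,5S)-3,5-bis(tert-butyldimethylsilyloxy)cyclohexan-1-one
Conditions: Dess–Martin periodinane, NaHCO3, CH2Cl2, 0 °C → rt
Reagents that add atoms: none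
Why: Dess–Martin oxidation of a secondary alcohol under buffered, amine-free conditions, which should avoid E1cB loss of the two β-silyloxy groups and give the meso ketone.

Step 4
Reactants: 4 (3R,5S)-3,5-bis(tert-butyldimethylsilyloxy)cyclohexan-1-one
Product: 6 (4S,6R)-4,6-bis(tert-butyldimethylsilyloxy)oxepan-2-one, via Criegee adduct 5 (not isolated)
Conditions: Sc(OTf)3 (5 mol%), N,N'-dioxide ligand from pipecolic acid 2,6-diisopropylanilide with a propane-1,3-diyl linker (5 mol%, the enantiomer that delivers the 4S,6R lactone), mCPBA (1.3 equiv), EtOAc, −20 °C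
Reagents that add atoms: 3-chloroperoxybenzoic acid, OOC(=O)c1cccc(Cl)c1
Why: The peracid adds to the scandium-bound carbonyl of 4 to give Criegee adduct 5, and the α-methylene held antiperiplanar to the O–O bond (C12, the one next to the 3R carbon) migrates to oxygen with loss of 3-chlorobenzoate, forming the C12–O bond and cutting C7–C12. The closest known reaction type is the Sc(OTf)3/chiral N,N'-dioxide-catalysed Baeyer–Villiger desymmetrisation of meso 3,5-disubstituted and prochiral 4-substituted cyclohexanones (matched by cyclohexanone monooxygenases), of which this bis-silyloxy ketone is a new member. The seven-membered ring arises by ring expansion through a 1,2-shift of a ring bond (six to seven) and not by a cyclisation. The bond formation creates no stereogenic carbon; C9 and C11, an enantiomorphic pair in meso 4, become the defined 4S and 6R centres of 6 once the catalyst has chosen the migrating methylene, and their syn relationship is inherited from the all-cis triol. The only selectivity required is between the two enantiotopic CH2 groups, since both are primary carbons of equal migratory aptitude and pose no regiochemical question. The chair locked by the two equatorial silyloxy groups presents these methylenes in fixed, mirror-related positions to the chiral scandium complex, and the weakly basic silyl ethers should leave the carbonyl as the only binding site. Low temperature and a mild Lewis acid are chosen so that no β-silyloxy group is lost.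

Step 5
Reactants: 6 (4S,6R)-4,6-bis(tert-butyldimethylsilyloxy)oxepan-2-one
Product: 7 (3S,5R)-3,5-bis(tert-butyldimethylsilyloxy)-6-hydroxy-N-methoxy-N-methylhexanamide
Conditions: MeNH(OMe)·HCl, Me3Al, CH2Cl2, 0 °C → rt; aq. KNaC4H4O6
Reagents that add atoms: N,O-dimethylhydroxylamine hydrochloride, CNOC.Cl
Why: Weinreb aminolysis of a lactone with the aluminium amide formed from Me3Al and the amine hydrochloride; acyl–oxygen cleavage at C7 frees the C12 primary alcohol and leaves both stereocentres untouched.

Step 6
Reactants: 7 (3S,5R)-3,5-bis(tert-butyldimethylsilyloxy)-6-hydroxy-N-methoxy-N-methylhexanamide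
Product: 8 (3S,5R)-3,5-bis(tert-butyldimethylsilyloxy)-N-methoxy-N-methyl-6-oxohexanamide
Conditions: Dess–Martin periodinane, NaHCO3, CH2Cl2, 0 °C
Reagents that add atoms: none
Why: Dess–Martin oxidation of the primary alcohol; the absence of base should keep the α-silyloxy centre C11 from epimerising, and the aldehyde is used at once without chromatography.

Step 7
Reactants: 8 (3S,5R)-3,5-bis(tert-butyldimethylsilyloxy)-N-methoxy-N-methyl-6-oxohexanamide; 9 octyltriphenylphosphonium bromide
Product: 11 (3S,5R,6Z)-3,5-bis(tert-butyldimethylsilyloxy)-N-methoxy-N-methyltetradec-6-enamide, via octylidenetriphenylphosphorane 10 (not isolated)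
Conditions: 9 (1.2 equiv), NaN(SiMe3)2 (1.15 equiv), THF, 0 °C; then 8, −78 → 0 °C
Reagents that add atoms: none
Why: Wittig olefination with a non-stabilised ylide forms C12=C13; at −78 °C the aldehyde should react far faster than the Weinreb amide, a slight deficit of base leaves no free amide base to epimerise C11, and the Z geometry is of no consequence because the alkene is reduced next.

Step 8
Reactants: 11 (3S,5R,6Z)-3,5-bis(tert-butyldimethylsilyloxy)-N-methoxy-N-methyltetradec-6-enamide
Product: 12 (3S,5S)-3,5-bis(tert-butyldimethylsilyloxy)-N-methoxy-N-methyltetradecanamide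
Conditions: H2 (1 atm), PtO2, EtOAc, rt
Reagents that add atoms: none
Why: Catalytic hydrogenation of the disubstituted alkene; platinum in a non-protic solvent is chosen over palladium to suppress double-bond migration towards C11 and hydrogenolysis of the allylic C–O bond, and the silyl ethers and the N–O bond should persist.

Step 9
Reactants: 12 (3S,5S)-3,5-bis(tert-butyldimethylsilyloxy)-N-methoxy-N-methyltetradecanamide
Product: 13 (3S,5S)-3,5-bis(tert-butyldimethylsilyloxy)tetradecanal
Conditions: iBu2AlH, THF, −78 °C; aq. KNaC4H4O6
Reagents that add atoms: none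
Why: Hydride reduction of a Weinreb amide stops at the aldehyde oxidation level because the carbonyl is released only on aqueous work-up; the β-silyloxy aldehyde is used directly.

Step 10
Reactants: 13 (3S,5S)-3,5-bis(tert-butyldimethylsilyloxy)tetradecanal
Product: 15 (4S,6R,8S)-6,8-bis(tert-butyldimethylsilyloxy)heptadec-1-en-4-ol, via diisopinocampheylborinate ester 14 (not isolated)
Conditions: (−)-Ipc2BOMe, CH2=CHCH2MgBr, Et2O, 0 °C → rt; then 13, −78 °C; NaOH, H2O2, 0 °C → rt
Reagents that add atoms: allylmagnesium bromide, C=CC[Mg]Br
Why: Brown asymmetric allylboration forms C6–C7 through a chair transition state in which the isopinocampheyl groups derived from (+)-α-pinene direct the allyl group to one aldehyde face (reagent control), which should give the 4S carbinol, C7 anti to C9; the β-silyloxy group exerts only a weak bias of its own.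

Step 11
Reactants: 15 (4S,6R,8S)-6,8-bis(tert-butyldimethylsilyloxy)heptadec-1-en-4-ol
Product: 16 (4S,6S,8S)-4,6,8-tris(tert-butyldimethylsilyloxy)heptadec-1-ene
Conditions: TBSOTf, 2,6-lutidine, CH2Cl2, −78 → 0 °C
Reagents that add atoms: tert-butyldimethylsilyl trifluoromethanesulfonate, CC(C)(C)[Si](C)(C)OS(=O)(=O)C(F)(F)F
Why: Silylation of a secondary alcohol with the silyl triflate; a third silyl ether at C7 prevents retro-aldol and elimination at the next aldehyde stage and, being a poor director, leaves the later aldol to catalyst control.

Step 12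
Reactants: 16 (4S,6S,8S)-4,6,8-tris(tert-butyldimethylsilyloxy)heptadec-1-ene
Product: 18 (3R,5S,7S)-3,5,7-tris(tert-butyldimethylsilyloxy)hexadecanal, via 1,2,4-trioxolane 17 (not isolated)
Conditions: O3, CH2Cl2, −78 °C; then PPh3, −78 °C → rt
Reagents that add atoms: ozone, [O-][O+]=O
Why: Ozonolysis of the only alkene with reductive work-up removes C4 of the allyl unit and should give the C5 aldehyde without touching the silyl ethers.

Step 13
Reactants: 18 (3R,5S,7S)-3,5,7-tris(tert-butyldimethylsilyloxy)hexadecanal; 19 1-methoxy-1,3-bis(trimethylsilyloxy)buta-1,3-diene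
Product: 21 methyl (5R,7S,9S,11S)-7,9,11-tris(tert-butyldimethylsilyloxy)-5-hydroxy-3-oxoicosanoate, via bis(trimethylsilyl) aldol adduct 20 (not isolated)
Conditions: (S)-BINOL (10 mol%), Ti(OiPr)4 (10 mol%), 4 Å MS, THF, −78 °C → rt; then TFA, −78 → 0 °C
Reagents that add atoms: none
Why: Vinylogous Mukaiyama aldol of the acetoacetate-derived diene, catalysed by the BINOL–titanium complex, forms C4–C5; the γ-carbon of 19 should add to the Si face of the titanium-bound aldehyde under catalyst control, giving the 5R carbinol syn to C7 against the weak 1,3-bias of the silyl ether; acid then removes the two trimethylsilyl groups.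

Step 14
Reactants: 21 methyl (5R,7S,9S,11S)-7,9,11-tris(tert-butyldimethylsilyloxy)-5-hydroxy-3-oxoicosanoate
Product: 22 (6R)-4-hydroxy-6-[(2S,4S,6S)-2,4,6-tris(tert-butyldimethylsilyloxy)pentadecyl]-5,6-dihydro-2H-pyran-2-one
Conditions: K2CO3, MeOH, 0 °C → rt; then 1 M HCl to pH 3
Reagents that add atoms: none
Why: Base-mediated lactonisation of a δ-hydroxy-β-keto ester; the C5 hydroxyl is the only free one, the six-membered ring closes by intramolecular transesterification, and the product is held as its stabilised enolate until acidification.

Step 15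
Reactants: 22 (6R)-4-hydroxy-6-[(2S,4S,6S)-2,4,6-tris(tert-butyldimethylsilyloxy)pentadecyl]-5,6-dihydro-2H-pyran-2-one
Product: 23 (6R)-4-hydroxy-6-[(2R,4S,6S)-2,4,6-trihydroxypentadecyl]-5,6-dihydro-2H-pyran-2-one
Conditions: 48% aq. HF, MeCN, 0 °C → rt
Reagents that add atoms: none
Why: Global desilylation with aqueous HF in acetonitrile; the enolised keto-lactone is itself acidic and should tolerate these conditions, and no stereocentre is involved.

## Compound list

1 | phloroglucinol (benzene-1,3,5-triol) | Oc1cc(O)cc(O)c1 | starting material
2 | all-cis-cyclohexane-1,3,5-triol (meso) | O[C@H]1C[C@@H](O)C[C@@H](O)C1 | intermediate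
3 | all-cis-3,5-bis(tert-butyldimethylsilyloxy)cyclohexan-1-ol (meso) | O[C@H]1C[C@@H](O[Si](C)(C)C(C)(C)C)C[C@@H](O[Si](C)(C)C(C)(C)C)C1 | intermediate
4 | (3R,5S)-3,5-bis(tert-butyldimethylsilyloxy)cyclohexan-1-one (cis, meso) | O=C1C[C@H](O[Si](C)(C)C(C)(C)C)C[C@H](O[Si](C)(C)C(C)(C)C)C1 | intermediate
5 | Criegee adduct: (3R,5S)-3,5-bis(tert-butyldimethylsilyloxy)-1-hydroxycyclohexyl 3-chlorobenzenecarboperoxoate | OC1(OOC(=O)c2cccc(Cl)c2)C[C@H](O[Si](C)(C)C(C)(C)C)C[C@H](O[Si](C)(C)C(C)(C)C)C1 | intermediate
6 | (4S,6R)-4,6-bis(tert-butyldimethylsilyloxy)oxepan-2-one | C1[C@H](O[Si](C)(C)C(C)(C)C)C[C@H](O[Si](C)(C)C(C)(C)C)CC(=O)O1 | intermediate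
7 | (3S,5R)-3,5-bis(tert-butyldimethylsilyloxy)-6-hydroxy-N-methoxy-N-methylhexanamide | OC[C@H](O[Si](C)(C)C(C)(C)C)C[C@H](O[Si](C)(C)C(C)(C)C)CC(=O)N(C)OC | intermediate
8 | (3S,5R)-3,5-bis(tert-butyldimethylsilyloxy)-N-methoxy-N-methyl-6-oxohexanamide | O=C[C@H](O[Si](C)(C)C(C)(C)C)C[C@H](O[Si](C)(C)C(C)(C)C)CC(=O)N(C)OC | intermediate
9 | octyltriphenylphosphonium bromide | CCCCCCCC[P+](c1ccccc1)(c1ccccc1)c1ccccc1.[Br-] | starting material
10 | octylidenetriphenylphosphorane | CCCCCCCC=P(c1ccccc1)(c1ccccc1)c1ccccc1 | intermediate
11 | (3S,5R,6Z)-3,5-bis(tert-butyldimethylsilyloxy)-N-methoxy-N-methyltetradec-6-enamide | CCCCCCC/C=C\[C@H](O[Si](C)(C)C(C)(C)C)C[C@H](O[Si](C)(C)C(C)(C)C)CC(=O)N(C)OC | intermediate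
12 | (3S,5S)-3,5-bis(tert-butyldimethylsilyloxy)-N-methoxy-N-methyltetradecanamide | CCCCCCCCC[C@H](O[Si](C)(C)C(C)(C)C)C[C@H](O[Si](C)(C)C(C)(C)C)CC(=O)N(C)OC | intermediate
13 | (3S,5S)-3,5-bis(tert-butyldimethylsilyloxy)tetradecanal | CCCCCCCCC[C@H](O[Si](C)(C)C(C)(C)C)C[C@H](O[Si](C)(C)C(C)(C)C)CC=O | intermediate
14 | (4S,6R,8S)-6,8-bis(tert-butyldimethylsilyloxy)heptadec-1-en-4-yl di[(−)-isopinocampheyl]borinate (isopinocampheyl groups from (+)-α-pinene) | CCCCCCCCC[C@H](O[Si](C)(C)C(C)(C)C)C[C@H](O[Si](C)(C)C(C)(C)C)C[C@H](CC=C)OB([C@@H]1C[C@@H]2C[C@H]([C@H]1C)C2(C)C)[C@@H]1C[C@@H]2C[C@H]([C@H]1C)C2(C)C | intermediate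
15 | (4S,6R,8S)-6,8-bis(tert-butyldimethylsilyloxy)heptadec-1-en-4-ol | CCCCCCCCC[C@H](O[Si](C)(C)C(C)(C)C)C[C@H](O[Si](C)(C)C(C)(C)C)C[C@@H](O)CC=C | intermediate
16 | (4S,6S,8S)-4,6,8-tris(tert-butyldimethylsilyloxy)heptadec-1-ene | CCCCCCCCC[C@H](O[Si](C)(C)C(C)(C)C)C[C@H](O[Si](C)(C)C(C)(C)C)C[C@@H](O[Si](C)(C)C(C)(C)C)CC=C | intermediate
17 | 3-[(2R,4S,6S)-2,4,6-tris(tert-butyldimethylsilyloxy)pentadecyl]-1,2,4-trioxolane (ring carbon configuration undefined) | CCCCCCCCC[C@H](O[Si](C)(C)C(C)(C)C)C[C@H](O[Si](C)(C)C(C)(C)C)C[C@@H](O[Si](C)(C)C(C)(C)C)CC1OCOO1 | intermediate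
18 | (3R,5S,7S)-3,5,7-tris(tert-butyldimethylsilyloxy)hexadecanal | CCCCCCCCC[C@H](O[Si](C)(C)C(C)(C)C)C[C@H](O[Si](C)(C)C(C)(C)C)C[C@@H](O[Si](C)(C)C(C)(C)C)CC=O | intermediate
19 | 1-methoxy-1,3-bis(trimethylsilyloxy)buta-1,3-diene | COC(O[Si](C)(C)C)=CC(=C)O[Si](C)(C)C | starting material
20 | methyl (5R,7R,9S,11S)-7,9,11-tris(tert-butyldimethylsilyloxy)-3,5-bis(trimethylsilyloxy)icos-2-enoate (enol ether geometry undefined) | CCCCCCCCC[C@H](O[Si](C)(C)C(C)(C)C)C[C@H](O[Si](C)(C)C(C)(C)C)C[C@@H](O[Si](C)(C)C(C)(C)C)C[C@@H](O[Si](C)(C)C)CC(O[Si](C)(C)C)=CC(=O)OC | intermediate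
21 | methyl (5R,7S,9S,11S)-7,9,11-tris(tert-butyldimethylsilyloxy)-5-hydroxy-3-oxoicosanoate | CCCCCCCCC[C@H](O[Si](C)(C)C(C)(C)C)C[C@H](O[Si](C)(C)C(C)(C)C)C[C@@H](O[Si](C)(C)C(C)(C)C)C[C@@H](O)CC(=O)CC(=O)OC | intermediate
22 | (6R)-4-hydroxy-6-[(2S,4S,6S)-2,4,6-tris(tert-butyldimethylsilyloxy)pentadecyl]-5,6-dihydro-2H-pyran-2-one | CCCCCCCCC[C@H](O[Si](C)(C)C(C)(C)C)C[C@H](O[Si](C)(C)C(C)(C)C)C[C@@H](O[Si](C)(C)C(C)(C)C)C[C@@H]1CC(O)=CC(=O)O1 | intermediate
23 | (6R)-4-hydroxy-6-[(2R,4S,6S)-2,4,6-trihydroxypentadecyl]-5,6-dihydro-2H-pyran-2-one | CCCCCCCCC[C@H](O)C[C@H](O)C[C@@H](O)C[C@@H]1CC(O)=CC(=O)O1 | target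

## Step count and weak points

Total: 15 steps. Longest linear sequence: 15 steps, from 1 to 23; compounds 9 and 19 are purchased.

**Step 4 (key step).** The most likely failure is poor discrimination between the two enantiotopic methylenes on this untested substrate. The stereocentres are remote from the carbonyl and the silyl groups are bulky, so the catalyst pocket may read them badly. A second failure mode is Lewis-acid-induced loss of a β-silyloxy group. The fallback sets out from 4 and returns at 7, cutting the same C7–C12 bond by a different mechanism. Enantioselective deprotonation of 4 with a chiral lithium amide, LiN[CH(CH3)Ph]2, in the presence of Me3SiCl at −78 °C should give the silyl enol ether (3R,5S)-3,5-bis(tert-butyldimethylsilyloxy)-1-(trimethylsilyloxy)cyclohex-1-ene F1. Ozonolysis with NaBH4 work-up cleaves C7=C12 to (3S,5R)-3,5-bis(tert-butyldimethylsilyloxy)-6-hydroxyhexanoic acid F2. Carbodiimide coupling with N,O-dimethylhydroxylamine then gives 7.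

**Step 13.** The likely failure is poor facial selectivity. The catalyst has to work against the substrate's 1,3-anti preference, and aliphatic aldehydes are the less favourable class for this catalyst. The fallback sets out from 15 and returns at 23. It fixes C5 by thermodynamic control instead. Cross-metathesis of 15 with methyl acrylate (second-generation Grubbs catalyst, (H2IMes)(PCy3)Cl2Ru=CHPh) should give methyl (2E,5S,7R,9S)-7,9-bis(tert-butyldimethylsilyloxy)-5-hydroxyoctadec-2-enoate F3. Benzaldehyde with catalytic KOtBu adds the hemiacetal alkoxide in conjugate fashion to give the all-equatorial acetal methyl 2-[(2R,4R,6S)-6-[(2R,4S)-2,4-bis(tert-butyldimethylsilyloxy)tridecyl]-2-phenyl-1,3-dioxan-4-yl]acetate F4, with C5 syn to C7. Claisen condensation with LiCH2CO2tBu gives tert-butyl 4-[(2R,4R,6S)-6-[(2R,4S)-2,4-bis(tert-butyldimethylsilyloxy)tridecyl]-2-phenyl-1,3-dioxan-4-yl]-3-oxobutanoate F5. Aqueous trifluoroacetic acid then removes the acetal, the silyl ethers and the tert-butyl group and closes the lactone to 23.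

**Step 7.** The likely failures are epimerisation at C11 of the α-silyloxy aldehyde under the basic ylide conditions and competing attack of the ylide on the Weinreb amide. The fallback sets out from 7 and returns at 12. It avoids the aldehyde altogether. Triflation of the primary alcohol (Tf2O, 2,6-lutidine, −78 °C) should give (2R,4S)-2,4-bis(tert-butyldimethylsilyloxy)-6-[methoxy(methyl)amino]-6-oxohexyl trifluoromethanesulfonate F6. Displacement with (n-C8H17)2CuLi at −78 → −30 °C, to which the amide is inert, forms the C12–C13 single bond directly.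

**Step 15.** The likely failure is acid-promoted side reaction of the finished pyranone during the slow removal of three secondary silyl ethers: addition of the freed C7 hydroxyl to C3, or lactone opening. The fallback sets out from 21 and returns at 23. It reverses the order so that the pyranone never meets HF. Desilylation of 21 with HF·pyridine should give methyl (5R,7R,9S,11S)-5,7,9,11-tetrahydroxy-3-oxoicosanoate F7, in reversible equilibrium with its cyclic hemiketal. Lactonisation with K2CO3 in methanol and careful acidification then deliver 23.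

## Further compounds

F1 | step 4 | (3R,5S)-3,5-bis(tert-butyldimethylsilyloxy)-1-(trimethylsilyloxy)cyclohex-1-ene | C[Si](C)(C)OC1=C[C@H](O[Si](C)(C)C(C)(C)C)C[C@H](O[Si](C)(C)C(C)(C)C)C1
F2 | step 4 | (3S,5R)-3,5-bis(tert-butyldimethylsilyloxy)-6-hydroxyhexanoic acid | OC[C@H](O[Si](C)(C)C(C)(C)C)C[C@H](O[Si](C)(C)C(C)(C)C)CC(=O)O
F3 | step 13 | methyl (2E,5S,7R,9S)-7,9-bis(tert-butyldimethylsilyloxy)-5-hydroxyoctadec-2-enoate | CCCCCCCCC[C@H](O[Si](C)(C)C(C)(C)C)C[C@H](O[Si](C)(C)C(C)(C)C)C[C@@H](O)C/C=C/C(=O)OC
F4 | step 13 | methyl 2-[(2R,4R,6S)-6-[(2R,4S)-2,4-bis(tert-butyldimethylsilyloxy)tridecyl]-2-phenyl-1,3-dioxan-4-yl]acetate | CCCCCCCCC[C@H](O[Si](C)(C)C(C)(C)C)C[C@H](O[Si](C)(C)C(C)(C)C)C[C@@H]1C[C@H](CC(=O)OC)O[C@H](c2ccccc2)O1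
F5 | step 13 | tert-butyl 4-[(2R,4R,6S)-6-[(2R,4S)-2,4-bis(tert-butyldimethylsilyloxy)tridecyl]-2-phenyl-1,3-dioxan-4-yl]-3-oxobutanoate | CCCCCCCCC[C@H](O[Si](C)(C)C(C)(C)C)C[C@H](O[Si](C)(C)C(C)(C)C)C[C@@H]1C[C@H](CC(=O)CC(=O)OC(C)(C)C)O[C@H](c2ccccc2)O1
F6 | step 7 | (2R,4S)-2,4-bis(tert-butyldimethylsilyloxy)-6-[methoxy(methyl)amino]-6-oxohexyl trifluoromethanesulfonate | FC(F)(F)S(=O)(=O)OC[C@H](O[Si](C)(C)C(C)(C)C)C[C@H](O[Si](C)(C)C(C)(C)C)CC(=O)N(C)OC
F7 | step 15 | methyl (5R,7R,9S,11S)-5,7,9,11-tetrahydroxy-3-oxoicosanoate | CCCCCCCCC[C@H](O)C[C@H](O)C[C@@H](O)C[C@@H](O)CC(=O)CC(=O)OC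
A1 | alternative 1 | C2-symmetric 3,5:7,9-bis(benzylidene acetal) of syn,anti,syn-undeca-1,10-diene-3,5,7,9-tetraol | C=C[C@H]1C[C@@H](C[C@@H]2C[C@H](C=C)O[C@H](c3ccccc3)O2)O[C@@H](c3ccccc3)O1
A2 | alternative 1 | (2E,5S,7S,9E)-undeca-2,9-diene-1,5,7,11-tetraol | OC/C=C/C[C@H](O)C[C@@H](O)C/C=C/CO
A3 | alternative 2 | methyl (3R,5S,6E,9S)-3-(tert-butyldimethylsilyloxy)-5,9-dihydroxyoctadec-6-enoate | CCCCCCCCC[C@H](O)C/C=C/[C@@H](O)C[C@@H](O[Si](C)(C)C(C)(C)C)CC(=O)OC
A4 | alternative 2 | methyl (3R)-3-(tert-butyldimethylsilyloxy)-5-oxopentanoate | O=CC[C@@H](O[Si](C)(C)C(C)(C)C)CC(=O)OC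
A5 | alternative 2 | decanal | CCCCCCCCCC=O
A6 | alternative 2 | 5,5-dimethyl-2-(propa-1,2-dien-1-yl)-1,3,2-dioxaborinane | C=C=CB1OCC(C)(C)CO1
A7 | alternative 3 | (4R)-4-substituted oxetan-2-one holding C3–C5, with the C7 silyl ether and the C9/C11 acetonide | CCCCCCCCC[C@H]1C[C@@H](C[C@@H](O[Si](C)(C)C(C)(C)C)C[C@@H]2CC(=O)O2)OC(C)(C)O1
A8 | alternative 3 | terminal C4–C5 epoxide with the C7 silyl ether and the C9/C11 acetonide | CCCCCCCCC[C@H]1C[C@@H](C[C@@H](O[Si](C)(C)C(C)(C)C)C[C@@H]2CO2)OC(C)(C)O1
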